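**What stays over.** Let each G find a partner in Z or L and count what stays over: this leftover S, cZ + cL − cG, is my own reckoning, and it supposes that L takes G one to one, as Z seems to. S is 0.120 M in the new flask, and without L it is 0.0200 M, so the sign is the same either way.

the same everywhere: X 0.20 M
- Wednesday's: G 0.18 M; Z 0.28 M (fed, over 1.0 min); L 0.10 M; run made earlier
- Monday's: G 0.18 M; Z 0.44 M (fed, over 1.0 min); L 0.10 M; run made earlier
- flask: G 0.180 M; Z 0.200 M (fed, over 1.0 min); L 0.100 M; time 40 min

- Wednesday's (time / min: D / %): 0.333: 14.2; 0.833: 15.7; 2.00: 9.5; 5.00: 1.1; 12.0: 0.2; 30.0: 0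
- Monday's (time / min: D / %): 0.333: 13.9; 0.833: 14.7; 2.00: 9.0; 5.00: 2.2; 12.0: 0; 30.0: 0.6

(standard deviation of a reading: 1 percentage point)

1. when, up to 40 min, the flask holds most D
2. the amount of D, in percent of the X charged, at that time

**Earlier runs.** S was 0.200 M on Wednesday and 0.360 M on Monday. Their readings at 0.833 min differ by 1 percentage point, with a scatter of 1 point, and by 12.0 min they stand at 0.2% and 0%.

**First instants.** In the new flask X meets the G charge while Z trickles in: at 0.333 min it has received 0.0666 M of Z. Wednesday's run read 14.2% of D there, which is 0.0284 M, much less than the G charged.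

**The middle.** I suppose that D gives G back as free G falls. The readings drop to 9.5% by 2.00 min, so I put the top inside the feed of 1.0 min, at about 15.7% near 0.833 min.

**The end.** Wednesday's run read 0% of D at 30.0 min, and I expect the new flask to stand close to that by 40 min, with about S of Z and L unused.

**The forecast.** It says 17% at 1 min, later and higher than my reckoning, on the ground that “Slower feed should give a slightly higher, later peak”.

**The result.** The flask gives 15.4% at 0.622 min.

    X + G ⇌ D (K = 15.0 M⁻¹, k = 0.120 M⁻¹ s⁻¹)
    Z + G ⇌ E (K = 140 M⁻¹, k = 0.170 M⁻¹ s⁻¹)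
    2 X → Q (k = 0.310 M⁻¹ s⁻¹)
    G + L → J (k = 0.180 M⁻¹ s⁻¹)

**Same count again.** The top of this flask is flat: D is still 14.5% at 1.00 min. At 40.0 min D is 0.0310%, and free Z and L together are 0.125 M, against S of 0.120 M. A neighbouring flask charged with 0.72 M of G has S of −0.420 M, so the count now leaves G over, 0.420 M of it. That neighbour holds 0.400 M of free G at 40.0 min. It reaches 48.9% of D at its best and still has 11.6% at 40.0 min.

The readings come from a simulation for substances that don't exist, and the scatter is random.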